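**Assumption:** the absolute configuration is exactly that of the given SMILES, i.e. the trans-dihydrobenzofuran is (2S,3R). No enantioselective version of the coupling in Step 2 is assumed, so that step gives racemate and the enantiomer is resolved in Step 3.

## Retrosynthetic overview
1. Target ← global TBS removal ← hydrogenation of a cyclohexene. The cis-1,3-diol and the trans 3-OH/4-OMe pair come from Red-Al opening of a syn (hydroxyl-directed) epoxy alcohol of a tertiary bis-allylic alcohol.
2. That bis-allylic ether ← Luche reduction and O-methylation of a p-quinol. The p-quinol comes from oxidative dearomatization (PIDA/H2O) of the free 4-hydroxyphenyl group on the finished dihydrobenzofuran. This breaks the aromaticity, and the two ring arms are then told apart by the epoxidation in Step 8.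
3. The trans-2-aryl-3-(silyloxymethyl)dihydrobenzofuran ← oxidative [3+2] of a 4-alkyl-guaiacol with a 4-silyloxycinnamyl silyl ether.
4. Ring order: dihydrobenzofuran first, then the cyclohexane by dearomatization.

## Route

**Step 1**
Reactants: 1 (E)-4-hydroxycinnamyl alcohol (p-coumaryl alcohol)
Product: 2 (E)-tert-butyl{3-[4-(tert-butyldimethylsilyloxy)phenyl]allyloxy}dimethylsilane (bis-TBS ether)
Conditions: TBSCl (2.3 equiv), imidazole, DMF, rt
Reagents that add atoms: TBSCl, CC(C)(C)[Si](C)(C)Cl
Why: Corey silylation masks both OH groups. The phenol stays inert in Step 2 and the allylic OH is protected for the rest of the route.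

**Step 2**
Reactants: 2; 3 methyl 3-(4-hydroxy-3-methoxyphenyl)propanoate (methyl dihydroferulate)
Product: 4 (±)-trans dihydrobenzofuran: methyl 3-[3-(TBSOCH2)-2-(4-TBSO-phenyl)-7-methoxy-2,3-dihydrobenzofuran-5-yl]propanoate
Conditions: 3 (1.5 equiv), 2 (1.0 equiv), PIDA (1.2 equiv), HFIP, –20 °C → rt
Reagents that add atoms: none
Why: Proposed new method: PIDA converts phenol 3 to a phenoxonium ion. The β-carbon of the electron-rich p-silyloxystyrene attacks its only free ortho position. The resulting p-silyloxybenzylic cation is trapped by the phenol oxygen, which gives the 2,3-dihydrobenzofuran. The closest known chemistry is PIFA-mediated phenol–alkene coupling and the Lewis-acid [3+2] of quinones with styrenes. The E-alkene gives the trans-2,3 relationship (thermodynamic closure of the open cation), and the product is racemic. The methyl ester blocks spirolactonization, and the ring-A para position is already substituted.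

**Step 3**
Reactants: 4
Product: 5 (2S,3R)-enantiomer of 4
Conditions: preparative chiral HPLC (Chiralpak IA, hexane/iPrOH); keep the (2S,3R) peak
Reagents that add atoms: none
Why: this sets the absolute configuration at C2 and C3. Neither centre is touched again.

**Step 4**
Reactants: 5
Product: 6 methyl 3-[(2S,3R)-3-(TBSOCH2)-2-(4-hydroxyphenyl)-7-methoxy-2,3-dihydrobenzofuran-5-yl]propanoate
Conditions: LiOAc·2H2O (0.2 equiv), DMF/H2O (50:1), rt
Reagents that add atoms: none
Why: mild acetate catalysis cleaves aryl silyl ethers selectively over the primary alkyl TBS ether and the methyl ester. This frees the ring-B phenol for dearomatization.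

**Step 5**
Reactants: 6
Product: 7 methyl 3-[(2S,3R)-3-(TBSOCH2)-2-(1-hydroxy-4-oxocyclohexa-2,5-dien-1-yl)-7-methoxy-2,3-dihydrobenzofuran-5-yl]propanoate (p-quinol)
Conditions: PIDA (1.1 equiv), MeCN/H2O 4:1, 0 °C, 30 min
Reagents that add atoms: water, O
Why: PIDA oxidizes the phenol ionically, which is selective over the aryl ethers of ring A. Water adds at the para (ipso) carbon, so the aromaticity is lost and the tertiary carbinol C1' is formed. C1' is not yet a stereocentre in 7 because its two ring arms are identical, so there is no selectivity problem at this step.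

**Step 6**
Reactants: 7
Product: 8 (2S,3R)-core carrying 2-(1,4-dihydroxycyclohexa-2,5-dien-1-yl), with the 4-OH trans to the tertiary 1-OH; SMILES below
Conditions: NaBH4 (1.0 equiv), CeCl3·7H2O, MeOH, –78 °C; buffered work-up (NaHCO3)
Reagents that add atoms: none
Why: Luche 1,2-reduction of the cross-conjugated dienone. Hydride enters from the face syn to the small tertiary OH and anti to the bulky dihydrobenzofuranyl group. The new 4-OH therefore ends up cis to that group, which is the relative configuration the target needs (4'-OMe cis to C2, trans to the 1'-OH). The bis-allylic tertiary alcohol is acid-labile and would aromatize, so it is kept neutral.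

**Step 7**
Reactants: 8
Product: 9 the 4-O-methyl ether of 8
Conditions: MeI (10 equiv), Ag2O (3 equiv), CH2Cl2, rt, dark
Reagents that add atoms: MeI, CI
Why: Purdie methylation under neutral conditions methylates the secondary allylic OH and leaves the hindered tertiary OH alone. The 4-methoxy group of the target is installed here with its stereochemistry already fixed.

**Step 8**
Reactants: 9
Product: 10 epoxy alcohol: the 2,3-epoxide on one ring arm of 9, on the same face as the tertiary OH and anti to OMe; the other alkene is intact
Conditions: VO(acac)2 (5 mol %), TBHP (1.1 equiv, decane), powdered NaHCO3, CH2Cl2, 0 °C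
Reagents that add atoms: TBHP, CC(C)(C)OO (supplies the epoxide O)
Why: Sharpless–Michaelson hydroxyl-directed epoxidation delivers oxygen syn to the tertiary OH, so the future C3'-OH will be cis to C1'-OH. The sterically anti OMe reinforces this face. Using one equivalent of oxidant breaks the symmetry by epoxidizing one of the two alkenes, which are diastereotopic because of the C2 stereocentre. That discrimination also fixes the configuration at C1'. The wrong-arm diastereomer is removed by chromatography.

**Step 9**
Reactants: 10
Product: 11 methyl-ester-free diol: COc1cc(CCCO)cc2c1O[C@H]([C@]1(O)C=C[C@H](OC)[C@@H](O)C1)[C@H]2CO-TBS (cyclohexene still present)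
Conditions: Red-Al (6 equiv), THF, 0 °C → rt; Rochelle salt work-up
Reagents that add atoms: none (hydride only)
Why: Red-Al opens 2,3-epoxy alcohols through the alkoxyaluminate, with hydride delivered anti to the epoxide O at the carbon next to the carbinol (C2'). This leaves a 1,3-syn diol in which the C3'-OH is cis to C1'-OH and trans to the 4'-OMe. The same reagent reduces the methyl ester to the 3-hydroxypropyl chain. TBS ethers, the aryl ethers and the isolated alkene survive.

**Step 10**
Reactants: 11
Product: 12 TBS-protected target
Conditions: H2 (1 atm), 10% Pd/C, EtOAc, rt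
Reagents that add atoms: none
Why: heterogeneous hydrogenation of the disubstituted cyclohexene. All cyclohexane stereocentres are already set. The benzylic C–O bond of the dihydrobenzofuran is not cleaved under these mild conditions.

**Step 11**
Reactants: 12
Product: 13 target
Conditions: TBAF (1.5 equiv), THF, 0 °C → rt
Reagents that add atoms: none
Why: fluoride removes the primary TBS ether. No stereocentre is affected.

## Compound list
1 | (E)-4-hydroxycinnamyl alcohol | OC/C=C/c1ccc(O)cc1 | starting material
2 | bis-TBS ether of 1 | CC(C)(C)[Si](C)(C)OC/C=C/c1ccc(O[Si](C)(C)C(C)(C)C)cc1 | intermediate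
3 | methyl 3-(4-hydroxy-3-methoxyphenyl)propanoate | COC(=O)CCc1ccc(O)c(OC)c1 | starting material
4 | (±)-trans dihydrobenzofuran (one enantiomer drawn) | COc1cc(CCC(=O)OC)cc2c1O[C@H](c1ccc(O[Si](C)(C)C(C)(C)C)cc1)[C@H]2CO[Si](C)(C)C(C)(C)C | intermediate
5 | (2S,3R)-enantiomer of 4 | COc1cc(CCC(=O)OC)cc2c1O[C@H](c1ccc(O[Si](C)(C)C(C)(C)C)cc1)[C@H]2CO[Si](C)(C)C(C)(C)C | intermediate
6 | phenol | COc1cc(CCC(=O)OC)cc2c1O[C@H](c1ccc(O)cc1)[C@H]2CO[Si](C)(C)C(C)(C)C | intermediate
7 | p-quinol | COc1cc(CCC(=O)OC)cc2c1O[C@H](C1(O)C=CC(=O)C=C1)[C@H]2CO[Si](C)(C)C(C)(C)C | intermediate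
8 | 1,4-diol (4-OH trans to 1-OH) | COc1cc(CCC(=O)OC)cc2c1O[C@H]([C@]1(O)C=C[C@H](O)C=C1)[C@H]2CO[Si](C)(C)C(C)(C)C | intermediate
9 | 4-methyl ether | COc1cc(CCC(=O)OC)cc2c1O[C@H]([C@]1(O)C=C[C@H](OC)C=C1)[C@H]2CO[Si](C)(C)C(C)(C)C | intermediate
10 | syn epoxy alcohol | COc1cc(CCC(=O)OC)cc2c1O[C@H]([C@]1(O)C=C[C@H](OC)[C@H]3O[C@H]31)[C@H]2CO[Si](C)(C)C(C)(C)C | intermediate
11 | cyclohexene diol with 3-hydroxypropyl chain | COc1cc(CCCO)cc2c1O[C@H]([C@]1(O)C=C[C@H](OC)[C@@H](O)C1)[C@H]2CO[Si](C)(C)C(C)(C)C | intermediate
12 | TBS-protected target | COc1cc(CCCO)cc2c1O[C@H]([C@]1(O)CC[C@H](OC)[C@@H](O)C1)[C@H]2CO[Si](C)(C)C(C)(C)C | intermediate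
13 | target | COc1cc(CCCO)cc2c1O[C@H]([C@]1(O)CC[C@H](OC)[C@@H](O)C1)[C@H]2CO | target

## Totals
- Total steps: 11, counting the HPLC resolution.
- Longest linear sequence: 11 steps from 1 (10 steps from 3).

## Three steps most likely to fail
1. **Step 8 (arm discrimination in the epoxidation).** The two alkenes are diastereotopic only through the remote C2 stereocentre, so the diastereomeric ratio may be poor.
2. **Step 2 (cross [3+2] of a free phenol with a styrene).** Chemoselectivity and yield are uncertain, because the phenol can be over-oxidized or the styrene can dimerize.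
   Fallback: Ag2O-mediated oxidative cross-coupling of methyl ferulate with an excess of methyl (E)-4-hydroxycinnamate. This gives the trans-2-(4-hydroxyphenyl)-3-CO2Me dihydrobenzofuran, and the esters are reduced later.
3. **Step 5 (PIDA dearomatization of an α-aryloxybenzyl phenol).** Deprotonation at the benzylic C–H could give a p-quinone methide and C–O fragmentation instead of the p-quinol.
   Fallback: dearomatize at a simple stage. Make the p-quinol of 4-vinylphenol, run the Luche, methylation, directed epoxidation and Red-Al sequence on it, and then build the dihydrobenzofuran from the vinyl carbinol. That construction would use cross-metathesis, Sharpless epoxidation, aryl-cuprate opening and Mitsunobu cyclization.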